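(The earlier runs and the new flask were computed for an exercise, noise included.)

The vessel was closed, stirred and held at one temperature. You asked me for a quick figure for the winter run at 20 min, with the hunch that past its slow opening the flask ran as a plain second-order reaction of starting material with partner.

| flask | starting material | partner | free catalyst | time |
|---|---|---|---|---|
| midnight | 0.300 M | 0.450 M | 0.0240 M |  |
| summer | 0.180 M | 0.330 M | 0.0240 M |  |
| noon | 0.300 M | 1.40 M | 0.0240 M |  |
| autumn | 0.300 M | 0.450 M | 0.0720 M |  |
| winter | 0.300 M | 0.450 M | 0.0240 M | 20 min |

| run | time / min | [product] / M |
|---|---|---|
| midnight run | 0.29 | 0.004 |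
| midnight run | 0.88 | 0 |
| midnight run | 1.7 | 0.002 |
| midnight run | 2.7 | 0.018 |
| midnight run | 3.8 | 0.039 |
| midnight run | 5.1 | 0.069 |
| midnight run | 6.5 | 0.102 |
| midnight run | 8.1 | 0.130 |
| summer run | 0.29 | 0 |
| summer run | 0.88 | 0.001 |
| summer run | 1.7 | 0.004 |
| summer run | 2.7 | 0.009 |
| summer run | 3.8 | 0.026 |
| summer run | 5.1 | 0.032 |
| summer run | 6.5 | 0.047 |
| summer run | 8.1 | 0.066 |
| noon run | 0.29 | 0 |
| noon run | 0.88 | 0 |
| noon run | 1.7 | 0.011 |
| noon run | 2.7 | 0.047 |
| noon run | 3.8 | 0.116 |
| noon run | 5.1 | 0.173 |
| noon run | 6.5 | 0.217 |
| noon run | 8.1 | 0.250 |
| autumn run | 0.29 | 0 |
| autumn run | 0.88 | 0.009 |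
| autumn run | 1.7 | 0.051 |
| autumn run | 2.7 | 0.102 |
| autumn run | 3.8 | 0.156 |
| autumn run | 5.1 | 0.202 |
| autumn run | 6.5 | 0.232 |
| autumn run | 8.1 | 0.251 |

(each reading ± 0.003 M)

- how the opening rate goes with [partner] round the charge of the midnight run: the exponent of the rate at two percent of starting material gone to product
- how the opening rate goes with [starting material] round the charge of the midnight run: the exponent of the rate at two percent of starting material gone to product (one fixed amount of product, the same in the runs compared)
- the summer run starts with 0.120 M less of starting material and of partner than the midnight run, and with no product. Compared where both hold the same amount of starting material, once fifteen percent of what the summer run was charged with has turned into product, is the summer run faster, slower or alike (within a tenth)?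
- product in the winter run at 20 min, as a share of the starting material charged

- Overall: starting material + partner -> product, with free catalyst as catalyst.
- Constant volume, constant temperature.
- "The second partner" is partner.
- An order is taken over about fifteen percent of the charge, up and down.

I took the hunch at its word. I wrote x for the fraction of the charged starting material turned to product, c for the starting material charged, and b for partner charged per starting material charged. In the midnight run b was 1.50, so starting material was the limiting reagent. The rate then integrated in closed form, with K the constant of the rate and d the delay, or induction period: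

dx/dt = K·c·(1 − x)(b − x)

G = ln[(b − x) / (b·(1 − x))] = K·c·(b − 1)·(t − d)

So, on that hunch, G had to climb on a straight line once the delay had passed. I read that line from two midnight readings:

at 5.1 min: x = 0.230, G = 0.0949

at 8.1 min: x = 0.433, G = 0.227

slope = 0.0440 min⁻¹, d = 2.95 min

The reading at 6.5 min gave G = 0.158, and the line gave 0.156 there, so I kept the hunch for the tail. Dividing the slope by the excess of partner over starting material in the charge gave K = 0.294 L mol⁻¹ min⁻¹. This is the pair constant: the rate of product per unit of starting material times partner once the delay is past, read at a free catalyst charge of 0.0240 M.

The winter flask had the midnight charge, with free catalyst 0.0240 M, so I ran the same line on and turned G back into x: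

G = slope·(t − d) = 0.751

x = b(e^G − 1) / (b·e^G − 1) = 77.1%

The forecast set the orders in partner and starting material at 0.33 and 0.33, called the summer run slower, and put the winter run at 76%, below my 77.1%, reading the opening as “a catalyst-dependent build-up, not autocatalysis”.

The winter run gave 78.0% at 20 min; round the midnight charge the opening orders were 0.56 in partner and 0.56 in starting material, and the summer run, held against the midnight run at equal starting material, came out slower. The scheme behind the readings was:

    2 active catalyst ⇌ catalyst dimer, settled at all times (1570 L mol⁻¹)
    catalyst dimer + starting material + partner → product + catalyst dimer (43.26 L² mol⁻² min⁻¹)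
    active catalyst + impurity → spent catalyst
    free catalyst → active catalyst (0.4050 min⁻¹)

The midnight run reached x = 0.5 at 9.48 min, and the pair constant with its delay put that point at 9.48 min. The summer run had free catalyst 0.0240 M, and I gave it the midnight delay as my own assumption. There the pair constant made a slope of 0.0440 min⁻¹ and put x = 0.5 at 11.5 min, and the summer run stood there at 11.4 min.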